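**Strategy.** Ring A is cut across C1–C10 and C2–C3 into a two-carbon acrylate unit (C1–C2) and the four-atom unit C10–C5–C4–C3 carried by a ring B cyclohexanone. The route exploits that C10 is alpha to a C9 carbonyl and that the quaternary C4 bears two arms (C3, C19) that are identical at the malonate level. A reductively generated C10 enolate adds to tert-butyl acrylate and the new ester enolate condenses with one malonate ester (Michael–Dieckmann), closing ring A and setting both quaternary centres C10 and C4. The precursor is a 2-methylidene-3-(methylmalonyl)cyclohexanone from a catalytic asymmetric Michael addition.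

Key step: step 4

Remark on numbering: atom numbers are those of the labdane skeleton (ring A: C1–C5, C10; ring B: C5–C10; C17 on C8; C18 and C19 on C4, C19 cis to C20; C20 on C10; side chain C11–C16). The target is (3S,4R,5S,9R,10S,13R).

Remark (assumption): the catalyst antipodes in steps 1 and 10 are those that give the configurations drawn; they are taken to be the (S)-binaphthoxide catalyst and (DHQ)2AQN.

Step 1
Reactants: 1 cyclohex-2-en-1-one; 2 dimethyl 2-methylpropanedioate
Product: 3 dimethyl 2-methyl-2-[(1S)-3-oxocyclohexyl]propanedioate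
Conditions: LiAl[(S)-1,1'-binaphthalene-2,2'-diolate]2 (10 mol %), KOtBu (9 mol %), 4 Å molecular sieves, THF, rt
Reagents that add atoms: none
Why: Heterobimetallic binaphthoxide-catalysed asymmetric Michael addition of a 2-substituted malonate to a cyclic enone; the catalyst selects the enone face and should set C5 as (S).

Step 2
Reactants: 3 dimethyl 2-methyl-2-[(1S)-3-oxocyclohexyl]propanedioate
Product: 4 dimethyl 2-methyl-2-[(1S)-4-methyl-3-oxocyclohexyl]propanedioate (epimers at the new methyl carbon)
Conditions: LiN(iPr)2, THF, −78 °C; MeI, −78 → −20 °C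
Reagents that add atoms: iodomethane CI
Why: Kinetic enolate alkylation at the alpha-methylene remote from the bulky quaternary substituent (future C8); the new centre is inconsequential because C8 becomes sp2 in step 7.

Step 3
Reactants: 4 dimethyl 2-methyl-2-[(1S)-4-methyl-3-oxocyclohexyl]propanedioate
Product: 7 dimethyl 2-methyl-2-[(1S)-4-methyl-2-methylidene-3-oxocyclohexyl]propanedioate, via Mannich base 5 (not isolated), via methiodide 6 (not isolated)
Conditions: LiN(iPr)2, THF, −78 °C; CH2=NMe2+ I−; then MeI, CH2Cl2, rt; then aq. NaHCO3, rt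
Reagents that add atoms: Eschenmoser's salt (N,N-dimethylmethyleneiminium iodide) C=[N+](C)C.[I-]
Why: Kinetic deprotonation should favour the methylene (future C10) over the C8 methine; Mannich reaction, N-quaternisation and E1cB elimination then give the alpha-methylene ketone.

Step 4
Reactants: 7 dimethyl 2-methyl-2-[(1S)-4-methyl-2-methylidene-3-oxocyclohexyl]propanedioate; 8 tert-butyl prop-2-enoate
Product: 11 ring A beta-keto ester (trans-decalin-3,9-dione bearing a C2 tert-butyl ester and an axial C4 methyl ester), via lithium enolate 9 (not isolated), via ester enolate 10 (not isolated)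
Conditions: LiBH(sBu)3, THF, −78 °C; tert-butyl acrylate, −78 °C → rt; aq. NH4Cl
Reagents that add atoms: none
Why: Conjugate hydride delivery to the exocyclic enone of 7 creates the C20 methyl and the regiodefined tetrasubstituted lithium enolate 9, which adds through C10 to the acrylate (C1–C10) to give ester enolate 10, whose C2 then attacks one of the two C4 methyl esters (C2–C3) with loss of methoxide; deprotonation of the resulting beta-keto ester makes the sequence irreversible. The closest known reaction type is the tandem Michael–Dieckmann (anionic four-plus-two) annulation, run on an enolate generated by trialkylborohydride conjugate reduction. Ring A closes in a 6-(enolexo)-exo-trig acyl substitution through a chair transition state. C10 is set by approach of the acrylate anti to the bulky C5 substituent, which after ring closure means the trans-decalin with axial C20; C4 is set by desymmetrisation of the malonate, the chair placing the unreacted ester axial (cis to C20) because an axial C18 methyl would meet C20 in a syn-pentane clash, and the reversible Claisen step lets this preference act; C2 and C8 stay epimeric and are erased in steps 5 and 7. The step needs Michael addition to outrun retro-Michael loss of the methylmalonyl group from 9 (low temperature, lithium counter-ion) and ring closure at C3 to win over attack by a C8 enolate, which could only give a bridged diketone that cannot be stabilised as an enolate and therefore reverts.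

Step 5
Reactants: 11 ring A beta-keto ester
Product: 12 methyl 3,9-dioxo trans-decalin-4-carboxylate (4-CH3, 8-CH3, 10-CH3; ester axial)
Conditions: CF3CO2H, CH2Cl2, rt; then toluene, 90 °C
Reagents that add atoms: none
Why: Acidolysis of the tert-butyl ester and thermal decarboxylation of the beta-keto acid; the methyl ester on quaternary C4 is stable to acid and cannot decarboxylate.

Step 6
Reactants: 12 diketo ester
Product: 13 3-hydroxy-9-keto ester (3-OH axial and trans to C20)
Conditions: LiBH(sBu)3, THF, −78 °C; aq. NH4Cl
Reagents that add atoms: none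
Why: The bulky hydride attacks the C3 ketone along the equatorial trajectory to give the axial alcohol (C3 S), while the C9 ketone, flanked by quaternary C10 and tertiary C8, should be too hindered to react.

Step 7
Reactants: 13 3-hydroxy-9-keto ester
Product: 14 C9 enol triflate (C8=C9; 3-OH and C4 methyl ester retained)
Conditions: KN(SiMe3)2 (2.2 equiv), THF, −78 → −20 °C; PhNTf2; aq. NH4Cl
Reagents that add atoms: N-phenylbis(trifluoromethanesulfonimide) O=S(=O)(N(c1ccccc1)S(=O)(=O)C(F)(F)F)C(F)(F)F
Why: After alkoxide formation the second equivalent of base removes the C8 hydrogen, the only enolisable position of the C9 ketone, and the potassium enolate is O-triflated (enol triflate formation); the hindered alkoxide should not be sulfonylated.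

Step 8
Reactants: 14 C9 enol triflate
Product: 15 3,19-diol enol triflate
Conditions: iBu2AlH, CH2Cl2, −78 → 0 °C; aq. KNaC4H4O6
Reagents that add atoms: none
Why: Aluminium hydride reduction of the neopentyl methyl ester to the primary alcohol C19; enol triflates are inert to this reagent at low temperature.

Step 9
Reactants: 15 3,19-diol enol triflate
Product: 17 3-O-acetyl 19-O-TBS enol triflate, via mono-TBS ether 16 (not isolated)
Conditions: TBSCl, imidazole, DMF, 0 °C; then Ac2O, DMAP, pyridine, 40 °C
Reagents that add atoms: tert-butyldimethylsilyl chloride CC(C)(C)[Si](C)(C)Cl; acetic anhydride CC(=O)OC(C)=O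
Why: Silylation should be selective for the primary hydroxyl over the hindered axial secondary one, which is then acetylated under nucleophilic catalysis in the same flask.

Step 10
Reactants: 18 3-methylglutaric anhydride; 19 2-(trimethylsilyl)ethanol
Product: 20 (3R)-3-methyl-5-oxo-5-[2-(trimethylsilyl)ethoxy]pentanoic acid
Conditions: (DHQ)2AQN (10 mol %), Et2O, −30 °C
Reagents that add atoms: none
Why: Cinchona-alkaloid-catalysed enantioselective alcoholysis (desymmetrisation) of the prochiral anhydride; the catalyst selects one of the two enantiotopic carbonyl groups and so sets C13.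

Step 11
Reactants: 20 half-ester
Product: 21 2-(trimethylsilyl)ethyl (3R)-5-hydroxy-3-methylpentanoate
Conditions: BH3·SMe2, THF, 0 °C → rt
Reagents that add atoms: none
Why: Borane reduces the carboxylic acid chemoselectively in the presence of the ester; the product is used directly to avoid lactonisation.

Step 12
Reactants: 21 hydroxy ester
Product: 22 2-(trimethylsilyl)ethyl (3S)-5-iodo-3-methylpentanoate
Conditions: I2, PPh3, imidazole, CH2Cl2, 0 °C
Reagents that add atoms: iodine II
Why: Appel-type iodination of the primary alcohol; the stereocentre is untouched (the descriptor changes only through CIP priority).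

Step 13
Reactants: 17 3-O-acetyl 19-O-TBS enol triflate; 22 2-(trimethylsilyl)ethyl (3S)-5-iodo-3-methylpentanoate
Product: 24 protected labd-8-ene (tetrasubstituted C8=C9 with the side chain on C9), via organozinc iodide 23 (not isolated)
Conditions: 22, Zn dust, LiCl, THF, 40 °C; then 17, Pd(OAc)2 (5 mol %), SPhos, THF/NMP, 60 °C
Reagents that add atoms: none
Why: Negishi sp2–sp3 cross-coupling; zinc insertion tolerates the ester, and hindered 2,6,6-trisubstituted cyclohexenyl triflates are established partners for alkylzinc reagents.

Step 14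
Reactants: 24 protected labd-8-ene
Product: 25 7-oxo-labd-8-ene (enone C7(=O)–C8=C9)
Conditions: CrO3, 3,5-dimethylpyrazole, CH2Cl2, −20 °C
Reagents that add atoms: chromium trioxide O=[Cr](=O)=O
Why: Allylic C–H oxidation to the conjugated enone; the ring methylene C7 should be preferred over C11, which is shielded by quaternary C10, and over the C17 methyl.

Step 15
Reactants: 25 7-oxo-labd-8-ene
Product: 26 allylic alcohol (7-OH cis to C20)
Conditions: NaBH4, CeCl3·7H2O, MeOH/THF, −40 → 0 °C
Reagents that add atoms: none
Why: Luche 1,2-reduction; axial hydride delivery from the face opposite the axial C20 methyl should give the pseudo-equatorial 7-alcohol cis to C20, as in steroidal 4-en-3-ones.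

Step 16
Reactants: 26 allylic alcohol
Product: 29 protected labd-7-ene (9-H trans to C20), via sulfonylhydrazine 27 (not isolated), via allylic diazene 28 (not isolated)
Conditions: 2-O2NC6H4SO2NHNH2, PPh3, EtO2CN=NCO2Et, N-methylmorpholine, THF, −30 °C → rt
Reagents that add atoms: none
Why: Myers reductive 1,3-transposition: Mitsunobu displacement with inversion at C7, loss of arenesulfinic acid to the allylic diazene, and retro-ene loss of N2 that delivers hydrogen to C9 on the face of nitrogen (trans to C20, C9 R) while moving the alkene to C7=C8.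

Step 17
Reactants: 29 protected labd-7-ene
Product: 30 (3S,4R,5S,9R,10S,13R)-3-acetoxy-19-hydroxylabd-7-en-15-oic acid (target)
Conditions: Bu4NF, THF, 0 °C → rt; aq. NH4Cl
Reagents that add atoms: none
Why: Fluoride removes the silyl ether and cleaves the 2-(trimethylsilyl)ethyl ester by beta-elimination in one operation; the hindered axial acetate should survive, and migration to O19 is geometrically impossible because O3 and C19 are anti-diaxial.

**Compound list**

1 | cyclohex-2-en-1-one | O=C1C=CCCC1 | starting material
2 | dimethyl 2-methylpropanedioate (dimethyl methylmalonate) | COC(=O)C(C)C(=O)OC | starting material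
3 | dimethyl 2-methyl-2-[(1S)-3-oxocyclohexyl]propanedioate | O=C1C[C@H](CCC1)C(C)(C(=O)OC)C(=O)OC | intermediate
4 | dimethyl 2-methyl-2-[(1S)-4-methyl-3-oxocyclohexyl]propanedioate, epimers at the ring methyl carbon | O=C1C[C@H](CCC1C)C(C)(C(=O)OC)C(=O)OC | intermediate
5 | Mannich base, 2-(dimethylaminomethyl) derivative of 4 (not isolated) | O=C1C(CN(C)C)[C@H](CCC1C)C(C)(C(=O)OC)C(=O)OC | intermediate
6 | methiodide of 5, trimethylammonium iodide (not isolated) | O=C1C(C[N+](C)(C)C)[C@H](CCC1C)C(C)(C(=O)OC)C(=O)OC.[I-] | intermediate
7 | dimethyl 2-methyl-2-[(1S)-4-methyl-2-methylidene-3-oxocyclohexyl]propanedioate | O=C1C(=C)[C@H](CCC1C)C(C)(C(=O)OC)C(=O)OC | intermediate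
8 | tert-butyl prop-2-enoate (tert-butyl acrylate) | C=CC(=O)OC(C)(C)C | starting material
9 | lithium enolate of the 2-methyl ketone, C9(OLi)=C10(CH3) (not isolated) | [Li+].[O-]C1=C(C)[C@H](CCC1C)C(C)(C(=O)OC)C(=O)OC | intermediate
10 | lithium ester enolate of the Michael adduct, C10 quaternary (not isolated) | [Li+].[O-]C(OC(C)(C)C)=CC[C@]1(C)[C@H](CCC(C)C1=O)C(C)(C(=O)OC)C(=O)OC | intermediate
11 | ring A beta-keto ester: trans-decalin-3,9-dione with CO2tBu on C2; equatorial CH3 and axial CO2CH3 (cis to C20) on C4; CH3 on C8 and C10; C4, C5, C10 as in the target; C2 and C8 epimer mixtures | O=C1C(C(=O)OC(C)(C)C)C[C@]2(C)[C@H](CCC(C)C2=O)[C@]1(C)C(=O)OC | intermediate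
12 | methyl 3,9-dioxo trans-decalin-4-carboxylate: as 11 without the C2 ester | O=C1CC[C@]2(C)[C@H](CCC(C)C2=O)[C@]1(C)C(=O)OC | intermediate
13 | 3-hydroxy-9-keto ester: 3-OH axial, trans to C20 and anti to the C19 ester | O[C@H]1CC[C@]2(C)[C@H](CCC(C)C2=O)[C@]1(C)C(=O)OC | intermediate
14 | C9 enol triflate: C8=C9, OTf on C9, CH3 on C8; 3-OH and C19 methyl ester retained | O[C@H]1CC[C@]2(C)[C@H](CCC(C)=C2OS(=O)(=O)C(F)(F)F)[C@]1(C)C(=O)OC | intermediate
15 | 3,19-diol enol triflate | O[C@H]1CC[C@]2(C)[C@H](CCC(C)=C2OS(=O)(=O)C(F)(F)F)[C@]1(C)CO | intermediate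
16 | 19-O-TBS ether of 15 (not isolated) | O[C@H]1CC[C@]2(C)[C@H](CCC(C)=C2OS(=O)(=O)C(F)(F)F)[C@]1(C)CO[Si](C)(C)C(C)(C)C | intermediate
17 | 3-O-acetyl 19-O-TBS enol triflate | CC(=O)O[C@H]1CC[C@]2(C)[C@H](CCC(C)=C2OS(=O)(=O)C(F)(F)F)[C@]1(C)CO[Si](C)(C)C(C)(C)C | intermediate
18 | 3-methylglutaric anhydride (4-methyloxane-2,6-dione) | CC1CC(=O)OC(=O)C1 | starting material
19 | 2-(trimethylsilyl)ethanol | C[Si](C)(C)CCO | starting material
20 | (3R)-3-methyl-5-oxo-5-[2-(trimethylsilyl)ethoxy]pentanoic acid | OC(=O)C[C@@H](C)CC(=O)OCC[Si](C)(C)C | intermediate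
21 | 2-(trimethylsilyl)ethyl (3R)-5-hydroxy-3-methylpentanoate | OCC[C@@H](C)CC(=O)OCC[Si](C)(C)C | intermediate
22 | 2-(trimethylsilyl)ethyl (3S)-5-iodo-3-methylpentanoate | ICC[C@@H](C)CC(=O)OCC[Si](C)(C)C | intermediate
23 | organozinc iodide from 22 (not isolated) | I[Zn]CC[C@@H](C)CC(=O)OCC[Si](C)(C)C | intermediate
24 | 2-(trimethylsilyl)ethyl 3-acetoxy-19-(TBS-oxy)labd-8-en-15-oate, tetrasubstituted C8=C9 | CC(=O)O[C@H]1CC[C@]2(C)[C@H](CCC(C)=C2CC[C@@H](C)CC(=O)OCC[Si](C)(C)C)[C@]1(C)CO[Si](C)(C)C(C)(C)C | intermediate
25 | 7-oxo derivative of 24, enone C7(=O)–C8=C9 | CC(=O)O[C@H]1CC[C@]2(C)[C@H](CC(=O)C(C)=C2CC[C@@H](C)CC(=O)OCC[Si](C)(C)C)[C@]1(C)CO[Si](C)(C)C(C)(C)C | intermediate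
26 | 7-hydroxy-labd-8-ene, 7-OH cis to C20 | CC(=O)O[C@H]1CC[C@]2(C)[C@H](C[C@@H](O)C(C)=C2CC[C@@H](C)CC(=O)OCC[Si](C)(C)C)[C@]1(C)CO[Si](C)(C)C(C)(C)C | intermediate
27 | N-(C7-allyl)-N-(2-nitrophenylsulfonyl)hydrazine, nitrogen on C7 trans to C20 (not isolated) | CC(=O)O[C@H]1CC[C@]2(C)[C@H](C[C@H](N(N)S(=O)(=O)c3ccccc3[N+](=O)[O-])C(C)=C2CC[C@@H](C)CC(=O)OCC[Si](C)(C)C)[C@]1(C)CO[Si](C)(C)C(C)(C)C | intermediate
28 | allylic diazene at C7 (not isolated) | CC(=O)O[C@H]1CC[C@]2(C)[C@H](C[C@H](N=N)C(C)=C2CC[C@@H](C)CC(=O)OCC[Si](C)(C)C)[C@]1(C)CO[Si](C)(C)C(C)(C)C | intermediate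
29 | 2-(trimethylsilyl)ethyl 3-acetoxy-19-(TBS-oxy)labd-7-en-15-oate, 9-H trans to C20 | CC(=O)O[C@H]1CC[C@]2(C)[C@H](CC=C(C)[C@H]2CC[C@@H](C)CC(=O)OCC[Si](C)(C)C)[C@]1(C)CO[Si](C)(C)C(C)(C)C | intermediate
30 | (3S,4R,5S,9R,10S,13R)-3-acetoxy-19-hydroxylabd-7-en-15-oic acid | CC(=O)O[C@H]1CC[C@]2(C)[C@H](CC=C(C)[C@H]2CC[C@@H](C)CC(=O)O)[C@]1(C)CO | target

**Step count.** Total steps: 17. Longest linear sequence: 14 steps (steps 1–9 and 13–17).

**Steps most likely to fail**

1. Step 4. Enolate 9 may lose the methylmalonyl group by retro-Michael fragmentation or start oligomerisation of the acrylate before ring closure, and the facial discrimination between the two ester groups on C4 may be low. The fallback sets out from 7: the enolate is generated as in step 4 and trapped with phenyl vinyl sulfone, whose alpha-sulfonyl carbanion does not propagate and acylates at C3 to give the beta-keto sulfone F1. Reductive desulfonylation with Al(Hg) in wet THF then gives 12, where the route is rejoined.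

2. Step 14. The oxidant may attack the side-chain allylic methylene C11 or the C17 methyl as well as C7, or over-oxidise the enone. The fallback sets out from 17 and moves the oxidation ahead of the coupling, where C7 is the only allylic methylene: Rh2(caprolactamate)4 with tBuOOH should convert 17 into the beta-triflyloxy enone F2. Negishi coupling of F2 with 23 under the conditions of step 13 then gives 25 directly.

3. Step 3. Deprotonation of 4 may occur partly at the C8 methine, and the exocyclic enone may isomerise into the ring during elimination. The fallback sets out from 4 and replaces enolate chemistry by an acid-mediated Mannich methylenation (paraformaldehyde, N-methylanilinium trifluoroacetate, THF, reflux). The anilinomethyl ketone F3 can eliminate only on the C10 side, because an adduct at C8 has no remaining alpha-hydrogen and reverts; this gives 7.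

**Further compounds**

F1 | step 4 | beta-keto sulfone: 12 bearing a phenylsulfonyl group on C2 | O=C1C(S(=O)(=O)c3ccccc3)C[C@]2(C)[C@H](CCC(C)C2=O)[C@]1(C)C(=O)OC
F2 | step 14 | beta-triflyloxy enone: 17 with a C7 ketone | CC(=O)O[C@H]1CC[C@]2(C)[C@H](CC(=O)C(C)=C2OS(=O)(=O)C(F)(F)F)[C@]1(C)CO[Si](C)(C)C(C)(C)C
F3 | step 3 | Mannich base of 4 with an N-methylanilinomethyl group on the future C10 | O=C1C(CN(C)c2ccccc2)[C@H](CCC1C)C(C)(C(=O)OC)C(=O)OC
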